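**First look.** I started with the easy step, laying the two earlier runs side by side.

| setting | violet | amber | flask |
|---|---|---|---|
| free monomer | 0.010 M | 0.010 M | 0.010 M |
| initiator | 50 µM | 75 µM | 100 µM |
| remark | run made earlier | run made earlier |  |
| time |  |  | 3.0 h |

- violet (time / h: monomer in chains / %, free monomer / %): 0.200: 0, 100.0; 0.500: 0.7, 99.6; 1.00: 1.3, 99.0; 1.50: 1.4, 97.5; 2.00: 3.0, 97.7; 3.00: 6.4, 93.3; 4.00: 9.9, 88.9
- amber (time / h: monomer in chains / %, free monomer / %): 0.200: 0, 100.7; 0.500: 0.2, 99.3; 1.00: 1.0, 98.3; 1.50: 2.6, 96.7; 2.00: 4.3, 95.0; 3.00: 9.2, 91.6; 4.00: 13.5, 86.0

(standard deviation of a reading: 0.5 percentage points)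

- the average divides the monomer in chains by the number of chains begun, living and dead together
- on the list of suspects stand: free monomer + initiator -> living end + monomer in chains; free monomer + initiator -> spent initiator A; 2 initiator -> spent initiator B; free monomer + living end -> monomer in chains + living end
- the earlier runs do not show the number of chains; that part of a forecast is a guess

- average number of monomer units in a chain (chains begun, living or dead) at 3.0 h
- part of the free monomer that has reacted at 3.0 h

**Slow start.** In the amber run, monomer in chains rose from 2.6% at 1.50 h to 9.2% at 3.00 h. That is twice the time and 3.54 times the amount, close to a square. I read it as an induction period: living ends build up steadily, and each one keeps adding monomer.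

**Two times.** So I needed just two times, the time of reading and one more. For this flask's initiator, the amber run gives 8.57 h and the violet run 8.39 h. This is the run-in time: the time at which the square, carried on, would bring the whole charge into chains. I took it to shorten with the root of the initiator charged, at this charge of free monomer. While the share in chains stays small, I reckoned it as the square of reading time over run-in time, so at 3.0 h I expected 12.3%. The readings do not show the number of chains, so I put no number on the average.

**The forecast.** The forecast said 10.8% and 30, adding “The chain count is a guess”.

**The result.** The flask gave 11.6% reacted and 82.7 units per chain.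

    free monomer + initiator → living end + monomer in chains (k = 7.10 M⁻¹ h⁻¹)
    free monomer + initiator → spent initiator A (k = 17.0 M⁻¹ h⁻¹)
    2 initiator → spent initiator B (k = 370 M⁻¹ h⁻¹)
    free monomer + living end → monomer in chains + living end, rate k4*[living end]*[free monomer] (k = 5000 M⁻¹ h⁻¹)

It held 11.3% in chains against my 12.3%. The hour of the reading is the largest single effect on the chain length: ten times later, this flask's average stands at 399, against 82.7. A neighbour flask with a quarter of this initiator has twice the run-in time, 17.1 h, so the square gives 3.07%, and at 3.00 h that neighbour held 3.11% in chains.

(The numbers in the tables come from a simulation with constants of no real substance, and the scatter is random.)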